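Everything rests on cutting both C–N bonds of the lactam ring (N2–C3 and N2–C1), which returns a racemic spirolactone and a serine ester. Two features are exploited. The N2–CH2CH2OH chain equals a decarboxylated serine residue. Spiro carbon C1, the N,O-ketal atom shared by the isoindolinone and naphtho[1,8-bc]furan rings, ionises reversibly in mild acid. One operation thus replaces ring oxygen O2 by nitrogen, builds the five-membered lactam and lets the serine stereocentre collect both C1 epimers into one diastereomer. The precursor is the 7-methoxy spiro[isobenzofuranone-naphthofuran] lactone with its C3' naphthol masked as a benzyl ether. Radical decarboxylation afterwards removes the auxiliary carbon.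

Key step: step 9

Locants: C1 is the spiro carbon, O2 or N2 the ring heteroatom, C3 the carbonyl carbon and C7 the methoxy-bearing carbon of ring A. Primed locants belong to the naphtho[1,8-bc]furan (O1', C2' = C1, C3' oxygenated, C7' methylated).

Assumption: the L-serine-derived substituent is taken to favour the (R) configuration at C1; should the balance lie on the (S) side, the commercial D-configured amino ester is substituted and the rest of the route is unchanged.

Step 1
Reactants: 1 4-(benzyloxy)benzaldehyde; 2 dimethyl succinate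
Product: 3 (E)-4-[4-(benzyloxy)phenyl]-3-(methoxycarbonyl)but-3-enoic acid
Conditions: t-BuOK (1.3 equiv), t-BuOH, 60 °C; then 1 M HCl
Reagents that add atoms: none
Why: Stobbe condensation: the succinate enolate adds to the aldehyde, the aldolate closes to a paraconic lactone and base-induced ring opening should give the (E) half-ester, in which the aryl group lies cis to the CH2CO2H arm as the next ring closure requires.

Step 2
Reactants: 3 (E)-4-[4-(benzyloxy)phenyl]-3-(methoxycarbonyl)but-3-enoic acid
Product: 4 methyl 4-acetoxy-6-(benzyloxy)-2-naphthoate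
Conditions: Ac2O, NaOAc, reflux (140 °C)
Reagents that add atoms: acetic anhydride, CC(=O)OC(C)=O
Why: Stobbe-type benzannulation (mixed anhydride, intramolecular acylation of one of the two equivalent ortho carbons, enolisation, O-acetylation), so that the benzyloxy group can only end up at C6, next to the peri position C5, and the ester carbon sits where the methyl group is needed.

Step 3
Reactants: 4 methyl 4-acetoxy-6-(benzyloxy)-2-naphthoate
Product: 5 methyl 4-acetoxy-6-(benzyloxy)-5-bromo-2-naphthoate
Conditions: NBS (1.05 equiv), MeCN, 0 °C to rt, dark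
Reagents that add atoms: N-bromosuccinimide, O=C1CCC(=O)N1Br
Why: Electrophilic aromatic bromination is placed at this stage on purpose, because the ester and acetoxy groups deactivate their own ring (a free 1-naphthol would be attacked at its C2 or C4), so the benzyloxy group should direct bromine to its alpha-type ortho carbon C5 and not to the less reactive beta carbon C7.

Step 4
Reactants: 5 methyl 4-acetoxy-6-(benzyloxy)-5-bromo-2-naphthoate
Product: 6 7-(benzyloxy)-8-bromo-3-(hydroxymethyl)naphthalen-1-ol
Conditions: LiAlH4 (2.5 equiv), THF, 0 °C; then EtOAc, sat. aq. potassium sodium tartrate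
Reagents that add atoms: none
Why: Hydride reduction of the ester to the primary benzylic alcohol with simultaneous reductive cleavage of the acetate, at a temperature at which aryl bromides and benzyl ethers are not touched.

Step 5
Reactants: 6 7-(benzyloxy)-8-bromo-3-(hydroxymethyl)naphthalen-1-ol
Product: 7 7-(benzyloxy)-8-bromo-3-(bromomethyl)naphthalen-1-ol
Conditions: CBr4 (1.5 equiv), PPh3 (1.5 equiv), CH2Cl2, 0 °C
Reagents that add atoms: carbon tetrabromide, BrC(Br)(Br)Br
Why: Appel reaction: only the primary alcohol gives an oxyphosphonium salt open to SN2 attack by bromide, the naphthol is returned on work-up, and the neutral medium avoids acid-induced migration of the ring bromine to the electron-rich naphthol ring.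

Step 6
Reactants: 7 7-(benzyloxy)-8-bromo-3-(bromomethyl)naphthalen-1-ol
Product: 8 7-(benzyloxy)-8-bromo-3-methylnaphthalen-1-ol
Conditions: LiEt3BH (3 equiv), THF, 0 °C; then aq. NH4Cl
Reagents that add atoms: none
Why: SN2 hydride displacement of a benzylic bromide by a trialkylborohydride (one equivalent is spent on the naphthol proton), a standard way to finish an ester-to-methyl reduction without hydrogenolysis, which the benzyl ether and the aryl bromide would not survive.

Step 7
Reactants: 8 7-(benzyloxy)-8-bromo-3-methylnaphthalen-1-ol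
Product: 11 3-(benzyloxy)-7-methyl-2H-naphtho[1,8-bc]furan-2-one, via dilithio naphtholate 9 (not isolated), via hydroxy acid 10 (not isolated)
Conditions: n-BuLi (2.3 equiv), THF, -78 °C; dry CO2, -78 °C to rt; 1 M HCl; TsOH·H2O (5 mol %), CH2Cl2, rt
Reagents that add atoms: carbon dioxide, O=C=O
Why: Bromine-lithium exchange on the preformed lithium naphtholate gives a peri O,C-dilithio species of a known type, carboxylation installs the C1 acid, and 8-hydroxy-1-naphthoic acids lactonise readily under acid catalysis.

Step 8
Reactants: 11 3-(benzyloxy)-7-methyl-2H-naphtho[1,8-bc]furan-2-one; 12 2-bromo-3-methoxybenzoic acid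
Product: 15 racemic 3'-(benzyloxy)-7-methoxy-7'-methyl-3H-spiro[isobenzofuran-1,2'-naphtho[1,8-bc]furan]-3-one, via dilithiated acid 13 (not isolated), via keto acid 14 (not isolated)
Conditions: 12 (1.5 equiv), n-BuLi (3.0 equiv), THF, -78 °C; add 11, -78 to -20 °C; 1 M HCl; TsOH·H2O (10 mol %), 4 Å MS, toluene, 60 °C
Reagents that add atoms: none
Why: Parham-type bromine-lithium exchange gives the lithium 2-lithiobenzoate with fixed regiochemistry and exact stoichiometry, its addition to the strained peri-lactone stops at the hindered diaryl ketone because ring opening releases a naphtholate, and acid-catalysed spiroketalisation-lactonisation (the closure known from fluoran dyes) forms C1 as a racemate, which is intended.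

Step 9
Reactants: 15 racemic 3'-(benzyloxy)-7-methoxy-7'-methyl-3H-spiro[isobenzofuran-1,2'-naphtho[1,8-bc]furan]-3-one; 16 O-benzyl-L-serine methyl ester hydrochloride
Product: 20 methyl (2S)-3-(benzyloxy)-2-[(1R)-3'-(benzyloxy)-7-methoxy-7'-methyl-3-oxospiro[isoindoline-1,2'-naphtho[1,8-bc]furan]-2-yl]propanoate, via free amino ester 17 (not isolated), via keto amide 18 (not isolated), via spiro epimer 19 (not isolated)
Conditions: 16, aq. NaHCO3/CH2Cl2 (free base, 1.3 equiv, used at once); 15, AcOH (1 equiv), toluene, 80 °C; then CSA (0.5 equiv), 4 Å MS, 45 °C until the epimer composition no longer changes; crystallise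
Reagents that add atoms: none
Why: The free amine attacks lactone carbonyl C3, which is an activated pseudo-ester because its leaving oxygen O2 collapses to the C1 ketone and the peri-naphthol, and this gives keto amide 18; under CSA the amide nitrogen then adds to the C1 carbonyl (or to its peri-oxygen-stabilised oxocarbenium form) in a 5-exo-trig closure of the lactam ring, water is lost and the C1-O1' bond of the naphthofuran is re-formed, likewise 5-exo-trig. The closest known reaction type is the conversion of xanthene-dye spirolactones into spirolactams by primary amines, combined with the equilibrium control that amino-acid-derived nitrogen substituents exert on the N,O-acetal carbon of bicyclic lactams. C1 is the only new stereocentre and is set thermodynamically: acid reversibly breaks C1-N2 (giving a planar 2-arylnaphthofuranylium ion, as in acid-opened dye lactams) or C1-O1' (giving an N-acyliminium ion), so 19 and 20 interconvert while the fixed serine carbon makes them unequal in energy, since its CO2Me and CH2OBn arms must lie over either the small O1' face or the crowded C2a'/C3'-OBn face of C1 (A(1,3)-type strain about the N2-C-alpha bond). Crystallisation of the favoured epimer out of the equilibrating mixture is available to raise the bias further. The step needs chemoselectivity for closure through nitrogen, secured by the benzyl cap on the serine oxygen (a free hydroxyl could trap the cation as an oxazolidine) and by the much higher electrophilicity of the acylal-type lactone compared with the amino ester's own methyl ester. It also needs the serine carbon to stay intact, which the weak acid, the aprotic solvent and the moderate temperature should ensure.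

Step 10
Reactants: 20 methyl (2S)-3-(benzyloxy)-2-[(1R)-3'-(benzyloxy)-7-methoxy-7'-methyl-3-oxospiro[isoindoline-1,2'-naphtho[1,8-bc]furan]-2-yl]propanoate
Product: 21 (2S)-3-(benzyloxy)-2-[(1R)-3'-(benzyloxy)-7-methoxy-7'-methyl-3-oxospiro[isoindoline-1,2'-naphtho[1,8-bc]furan]-2-yl]propanoic acid
Conditions: Me3SnOH (5 equiv), 1,2-dichloroethane, 70 °C; then cold 0.5 M HCl wash
Reagents that add atoms: trimethyltin hydroxide, C[Sn](C)(C)O
Why: Mild ester hydrolysis with trimethyltin hydroxide is chosen over alkali hydroxide to avoid E1cB loss of benzyl alcohol from the beta-alkoxy ester; C1 is untouched and any epimerisation at the serine carbon would be harmless because that centre is erased in step 12.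

Step 11
Reactants: 21 (2S)-3-(benzyloxy)-2-[(1R)-3'-(benzyloxy)-7-methoxy-7'-methyl-3-oxospiro[isoindoline-1,2'-naphtho[1,8-bc]furan]-2-yl]propanoic acid
Product: 22 1,3-dioxoisoindolin-2-yl ester of acid 21
Conditions: N-hydroxyphthalimide (1.1 equiv), DIC (1.1 equiv), DMAP (10 mol %), CH2Cl2, 0 °C to rt
Reagents that add atoms: N-hydroxyphthalimide, O=C1c2ccccc2C(=O)N1O
Why: Steglich-type carbodiimide esterification gives the redox-active N-hydroxyphthalimide ester under neutral conditions that leave the N,O-ketal closed.

Step 12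
Reactants: 22 1,3-dioxoisoindolin-2-yl ester of acid 21
Product: 23 (1R)-3'-(benzyloxy)-2-[2-(benzyloxy)ethyl]-7-methoxy-7'-methylspiro[isoindoline-1,2'-naphtho[1,8-bc]furan]-3-one
Conditions: Ru(bpy)3(PF6)2 (1 mol %), Hantzsch ester (1.5 equiv), degassed CH2Cl2, blue LEDs (450 nm), rt
Reagents that add atoms: none
Why: Photoredox reductive decarboxylation of a redox-active ester (a tin-free relative of the Barton decarboxylation): single-electron reduction expels phthalimide anion and CO2, and the stabilised alpha-amido radical takes hydrogen from the Hantzsch ester, which turns the serine residue into the 2-(benzyloxy)ethyl chain without acid or base, so C1 should keep its configuration.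

Step 13
Reactants: 23 (1R)-3'-(benzyloxy)-2-[2-(benzyloxy)ethyl]-7-methoxy-7'-methylspiro[isoindoline-1,2'-naphtho[1,8-bc]furan]-3-one
Product: 24 (1R)-3'-hydroxy-2-(2-hydroxyethyl)-7-methoxy-7'-methylspiro[isoindoline-1,2'-naphtho[1,8-bc]furan]-3-one
Conditions: H2 (1 atm), 10% Pd/C (neutral, prewashed), EtOAc-EtOH 1:1, rt; stopped at full conversion, filtered, no acid or base in the work-up
Reagents that add atoms: none
Why: Catalytic hydrogenolysis removes the aryl and the alkyl benzyl ether in one neutral operation, so that only a single step is run on the spiro centre after its guarding stereocentre has gone, and the fully substituted C1 is sterically shielded from the catalyst surface.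

Compound list
1 | 4-(benzyloxy)benzaldehyde | O=Cc1ccc(OCc2ccccc2)cc1 | starting material
2 | dimethyl succinate | COC(=O)CCC(=O)OC | starting material
3 | (E)-4-[4-(benzyloxy)phenyl]-3-(methoxycarbonyl)but-3-enoic acid | COC(=O)/C(CC(=O)O)=C/c1ccc(OCc2ccccc2)cc1 | intermediate
4 | methyl 4-acetoxy-6-(benzyloxy)-2-naphthoate | COC(=O)c1cc(OC(C)=O)c2cc(OCc3ccccc3)ccc2c1 | intermediate
5 | methyl 4-acetoxy-6-(benzyloxy)-5-bromo-2-naphthoate | COC(=O)c1cc(OC(C)=O)c2c(Br)c(OCc3ccccc3)ccc2c1 | intermediate
6 | 7-(benzyloxy)-8-bromo-3-(hydroxymethyl)naphthalen-1-ol | OCc1cc(O)c2c(Br)c(OCc3ccccc3)ccc2c1 | intermediate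
7 | 7-(benzyloxy)-8-bromo-3-(bromomethyl)naphthalen-1-ol | BrCc1cc(O)c2c(Br)c(OCc3ccccc3)ccc2c1 | intermediate
8 | 7-(benzyloxy)-8-bromo-3-methylnaphthalen-1-ol | Cc1cc(O)c2c(Br)c(OCc3ccccc3)ccc2c1 | intermediate
9 | lithium 7-(benzyloxy)-8-lithio-3-methylnaphthalen-1-olate (not isolated) | Cc1cc(O[Li])c2c([Li])c(OCc3ccccc3)ccc2c1 | intermediate
10 | 2-(benzyloxy)-8-hydroxy-6-methyl-1-naphthoic acid (not isolated) | Cc1cc(O)c2c(C(=O)O)c(OCc3ccccc3)ccc2c1 | intermediate
11 | 3-(benzyloxy)-7-methyl-2H-naphtho[1,8-bc]furan-2-one | O=C1Oc2cc(C)cc3ccc(OCc4ccccc4)c1c23 | intermediate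
12 | 2-bromo-3-methoxybenzoic acid | COc1cccc(C(=O)O)c1Br | starting material
13 | lithium 2-lithio-3-methoxybenzoate (not isolated) | COc1cccc(C(=O)O[Li])c1[Li] | intermediate
14 | 2-[2-(benzyloxy)-8-hydroxy-6-methyl-1-naphthoyl]-3-methoxybenzoic acid (not isolated) | COc1cccc(C(=O)O)c1C(=O)c1c(OCc2ccccc2)ccc2cc(C)cc(O)c12 | intermediate
15 | racemic 3'-(benzyloxy)-7-methoxy-7'-methyl-3H-spiro[isobenzofuran-1,2'-naphtho[1,8-bc]furan]-3-one | COc1cccc2c1C1(Oc3cc(C)cc4ccc(OCc5ccccc5)c1c34)OC2=O | intermediate
16 | O-benzyl-L-serine methyl ester hydrochloride | Cl.N[C@@H](COCc1ccccc1)C(=O)OC | starting material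
17 | O-benzyl-L-serine methyl ester, free base (not isolated) | N[C@@H](COCc1ccccc1)C(=O)OC | intermediate
18 | methyl N-{2-[2-(benzyloxy)-8-hydroxy-6-methyl-1-naphthoyl]-3-methoxybenzoyl}-O-benzyl-L-serinate (not isolated) | COc1cccc(C(=O)N[C@@H](COCc2ccccc2)C(=O)OC)c1C(=O)c1c(OCc2ccccc2)ccc2cc(C)cc(O)c12 | intermediate
19 | (1S,2S) spiro epimer of 20 (not isolated, equilibrates) | COc1cccc2c1[C@]1(Oc3cc(C)cc4ccc(OCc5ccccc5)c1c34)N([C@@H](COCc5ccccc5)C(=O)OC)C2=O | intermediate
20 | methyl (2S)-3-(benzyloxy)-2-[(1R)-3'-(benzyloxy)-7-methoxy-7'-methyl-3-oxospiro[isoindoline-1,2'-naphtho[1,8-bc]furan]-2-yl]propanoate | COc1cccc2c1[C@@]1(Oc3cc(C)cc4ccc(OCc5ccccc5)c1c34)N([C@@H](COCc5ccccc5)C(=O)OC)C2=O | intermediate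
21 | (2S)-3-(benzyloxy)-2-[(1R)-3'-(benzyloxy)-7-methoxy-7'-methyl-3-oxospiro[isoindoline-1,2'-naphtho[1,8-bc]furan]-2-yl]propanoic acid | COc1cccc2c1[C@@]1(Oc3cc(C)cc4ccc(OCc5ccccc5)c1c34)N([C@@H](COCc5ccccc5)C(=O)O)C2=O | intermediate
22 | 1,3-dioxoisoindolin-2-yl ester of acid 21 | COc1cccc2c1[C@@]1(Oc3cc(C)cc4ccc(OCc5ccccc5)c1c34)N([C@@H](COCc5ccccc5)C(=O)ON5C(=O)c6ccccc6C5=O)C2=O | intermediate
23 | (1R)-3'-(benzyloxy)-2-[2-(benzyloxy)ethyl]-7-methoxy-7'-methylspiro[isoindoline-1,2'-naphtho[1,8-bc]furan]-3-one | COc1cccc2c1[C@@]1(Oc3cc(C)cc4ccc(OCc5ccccc5)c1c34)N(CCOCc5ccccc5)C2=O | intermediate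
24 | (1R)-3'-hydroxy-2-(2-hydroxyethyl)-7-methoxy-7'-methylspiro[isoindoline-1,2'-naphtho[1,8-bc]furan]-3-one | COc1cccc2c1[C@@]1(Oc3cc(C)cc4ccc(O)c1c34)N(CCO)C2=O | target

Total step count: 13. Longest linear sequence: 13 steps (1 to 24); 12 and 16 are bought and enter directly.

Steps most likely to fail

1. Step 9. The energy gap between the two C1 epimers may be too small for a useful funnel. The weakly nucleophilic, alpha-branched amine may also open the lactone too slowly. The fallback sets out from 15 and returns at 23.
   - 15 is condensed in the same manner with commercial 2-(benzyloxy)ethan-1-amine, an unhindered primary amine, to give racemic dibenzyl lactam F1.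
   - Preparative chromatography on a polysaccharide-carbamate chiral phase separates 23 from (S)-dibenzyl lactam F2.
   - F2 is racemised with CSA back to the racemate and recycled. Steps 10 to 12 then fall away.

2. Step 8. The doubly ortho-substituted, aggregated dianion may add too slowly to a carbonyl flanked by the C3' benzyloxy group, so that protonation of the aryllithium on warming takes over. The fallback sets out from 11 and returns at 15.
   - Commercial 2-bromo-3-methoxybenzonitrile undergoes bromine-lithium exchange (n-BuLi, 1.0 equiv, THF, -90 °C). This gives the monoanionic, sterically slimmer 2-cyano-6-methoxyphenyllithium F3.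
   - F3 adds to 11 to give keto nitrile F4 after a neutral quench.
   - Warming with 2 M HCl in THF lets the peri-hemiketal hydroxyl add to the nitrile (intramolecular Pinner-type closure) to give spiro imidate F5. Hydrolysis of F5 in the same medium gives 15.

3. Step 13. The primary alkyl benzyl ether cleaves more slowly than the aryl one. The prolonged contact with Pd and H2 may start hydrogenolysis of the strained, doubly benzylic C1-O1' bond, or acidic catalyst sites may open and racemise the now unguarded C1. The fallback sets out from 15 and returns at 24.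
   - L-Serine methyl ester hydrochloride is silylated (TBSCl, imidazole, CH2Cl2) to O-TBS-L-serine methyl ester F6.
   - F6 is carried through the step 9 protocol (dry and aprotic, so the silyl ether should hold) to silyl lactam ester F7.
   - The chemistry of steps 10 to 12 then gives silyl lactam acid F8, silyl redox-active ester F9 and silyloxyethyl lactam F10.
   - TBAF buffered with AcOH (THF, 0 °C), used while the naphthol is still capped, gives hydroxyethyl lactam F11.
   - Only the fast aryl benzyl ether cleavage remains (10% Pd/C, H2, EtOAc, short contact), and it gives 24.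

Further compounds
F1 | step 9 | racemic 3'-(benzyloxy)-2-[2-(benzyloxy)ethyl]-7-methoxy-7'-methylspiro[isoindoline-1,2'-naphtho[1,8-bc]furan]-3-one | COc1cccc2c1C1(Oc3cc(C)cc4ccc(OCc5ccccc5)c1c34)N(CCOCc5ccccc5)C2=O
F2 | step 9 | (1S)-3'-(benzyloxy)-2-[2-(benzyloxy)ethyl]-7-methoxy-7'-methylspiro[isoindoline-1,2'-naphtho[1,8-bc]furan]-3-one | COc1cccc2c1[C@]1(Oc3cc(C)cc4ccc(OCc5ccccc5)c1c34)N(CCOCc5ccccc5)C2=O
F3 | step 8 | 2-cyano-6-methoxyphenyllithium | COc1cccc(C#N)c1[Li]
F4 | step 8 | 2-[2-(benzyloxy)-8-hydroxy-6-methyl-1-naphthoyl]-3-methoxybenzonitrile | COc1cccc(C#N)c1C(=O)c1c(OCc2ccccc2)ccc2cc(C)cc(O)c12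
F5 | step 8 | racemic 3'-(benzyloxy)-7-methoxy-7'-methyl-3H-spiro[isobenzofuran-1,2'-naphtho[1,8-bc]furan]-3-imine | COc1cccc2c1C1(Oc3cc(C)cc4ccc(OCc5ccccc5)c1c34)OC2=N
F6 | step 13 | O-(tert-butyldimethylsilyl)-L-serine methyl ester | N[C@@H](CO[Si](C)(C)C(C)(C)C)C(=O)OC
F7 | step 13 | methyl (2S)-3-(tert-butyldimethylsilyloxy)-2-[(1R)-3'-(benzyloxy)-7-methoxy-7'-methyl-3-oxospiro[isoindoline-1,2'-naphtho[1,8-bc]furan]-2-yl]propanoate | COc1cccc2c1[C@@]1(Oc3cc(C)cc4ccc(OCc5ccccc5)c1c34)N([C@@H](CO[Si](C)(C)C(C)(C)C)C(=O)OC)C2=O
F8 | step 13 | carboxylic acid from F7 | COc1cccc2c1[C@@]1(Oc3cc(C)cc4ccc(OCc5ccccc5)c1c34)N([C@@H](CO[Si](C)(C)C(C)(C)C)C(=O)O)C2=O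
F9 | step 13 | 1,3-dioxoisoindolin-2-yl ester of F8 | COc1cccc2c1[C@@]1(Oc3cc(C)cc4ccc(OCc5ccccc5)c1c34)N([C@@H](CO[Si](C)(C)C(C)(C)C)C(=O)ON5C(=O)c6ccccc6C5=O)C2=O
F10 | step 13 | (1R)-3'-(benzyloxy)-2-[2-(tert-butyldimethylsilyloxy)ethyl]-7-methoxy-7'-methylspiro[isoindoline-1,2'-naphtho[1,8-bc]furan]-3-one | COc1cccc2c1[C@@]1(Oc3cc(C)cc4ccc(OCc5ccccc5)c1c34)N(CCO[Si](C)(C)C(C)(C)C)C2=O
F11 | step 13 | (1R)-3'-(benzyloxy)-2-(2-hydroxyethyl)-7-methoxy-7'-methylspiro[isoindoline-1,2'-naphtho[1,8-bc]furan]-3-one | COc1cccc2c1[C@@]1(Oc3cc(C)cc4ccc(OCc5ccccc5)c1c34)N(CCO)C2=O
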